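The ratio that mattered for the next flask was Gy gained per day to Ul standing in solution. Solid Zu dissolves to Ux, Ux passes reversibly into Ul, Gy and Vo, and with Lx it goes on to Qa.

| flask | Zu | Lx | remark | time |
|---|---|---|---|---|
| south-east | 0.62 M | 0.42 M | run made earlier |  |
| north-east | 0.62 M | 0.93 M | run made earlier |  |
| flask | 0.62 M | 0.620 M |  | 12 d |

| run | time / d | Ul / % | Gy / % |
|---|---|---|---|
| south-east | 2.08 | 5.9 | 2.1 |
| south-east | 4.00 | 6.3 | 4.5 |
| south-east | 6.00 | 7.0 | 8.5 |
| south-east | 8.00 | 7.0 | 10.8 |
| south-east | 10.0 | 6.9 | 13.3 |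
| south-east | 12.0 | 7.0 | 16.3 |
| south-east | 15.0 | 7.7 | 21.0 |
| north-east | 0.833 | 1.8 | 0.6 |
| north-east | 2.00 | 4.2 | 2.2 |
| north-east | 4.00 | 5.1 | 4.2 |
| north-east | 6.00 | 5.8 | 7.4 |
| north-east | 8.00 | 6.0 | 9.6 |
| north-east | 12.0 | 3.2 | 11.9 |
| north-east | 15.0 | 1.3 | 12.4 |

(readings scatter by 0.5 percentage points)

- as a solid, counted per litre of solution: Zu
- reactions considered so far: Ux <-> Ul; Ux <-> Gy; Ux <-> Vo; Zu <-> Ux; Ux + Lx -> Qa
- at the start none of Zu is in solution
- what has only dissolved of Zu counts as not reacted
- the reaction counts as stopped when no species that holds the Zu changes by six tenths of a point or more over the second half of the time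

- at 12 d, what has stopped the reaction, if anything has (for what has run out or reacted, a solid counts together with what of it has only dissolved) (forward and back rates have come level / all of Zu has reacted / it is still moving)
- amount of Ul at 12 d, in percent of the Zu charged
- amount of Gy at 12 d, in percent of the Zu charged

While solid stood, I froze c(Ux) and c(Ul) as nearly constant, a quasi-steady state, so that Gy should grow in step with time. The south-east run, with 16.3% of Gy against 7.0% of Ul after 12.0 d, gave 0.194 /d, the leak ratio: Gy gained per day for each point of Ul standing. The north-east run gave 0.200 /d at 8.00 d.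

My decision was when to read a flask charged with 0.620 M of Lx. I took the ratio to hold while Ul stood, and in the north-east run Ul stood at 6.0% at 8.00 d but had fallen to 3.2% at 12.0 d. Taking the drain of Ux into Qa as proportional to c(Lx), I scaled that time to 12.0 d, so I set the reading there and no later. With Ul midway between the two runs, at 6.50%, my reckoning gave 15.1% of Gy.

The forecast said it is still moving, with Ul 6.3% (5% to 7.2%) and Gy 15% (13.5% to 16.3%): “Gy is still rising, so the reaction is still moving”.

At 12 d the flask gave it is still moving, with Ul 7.20%, Gy 15.4% and solid Zu 4.46%.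

    Ux ⇌ Ul (K = 1.00, k = 1.04 × 10⁻⁵ /s)
    Ux ⇌ Gy (K = 146, k = 2.29 × 10⁻⁶ /s)
    Ux ⇌ Vo (K = 1.50, k = 1.16 × 10⁻⁶ /s)
    Zu ⇌ Ux, rate k4*(cs4 - [Ux]) while solid is left; crystals form when [Ux] > cs4 (solubility = 0.0550 M, k = 3.94 × 10⁻⁵ /s)
    Ux + Lx → Qa (k = 2.19 × 10⁻⁵ /M/s)

On this flask the leak ratio, times its Ul and time, gives 16.8% of Gy. The neighbouring flask took 2.5 M of Zu, with Lx and time held. Its Ul, 1.79% of a larger charge, is 0.0447 M, against 0.0447 M in the flask. The same ratio gives that neighbouring flask 4.17% of Gy, and its Gy stood at 3.82%.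

The data were generated by integration for an exercise; noise was put on by code.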